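**Retrosynthetic overview**

- The plan rests on the vicinal pair C8 (tertiary OH, shared by the ten-membered ring and the lactone ring) and C9 (OAc), which sit cis on the ten-membered ring. They are read as a pinacol, so the ten-membered ring is closed last at C8–C9 by SmI2 coupling of a C9 aldehyde on ring A with a C8 ketone in a 5-methoxy-4-methyloxolan-3-one (37 → 38).
- The β-methoxy ketone of 37 can lose methanol and epimerise at C7 and C17, so it is made only in the step before the coupling, by buffered oxidation of a C8/C9 diol whose stereocentres are already fixed.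
- The seco chain is joined at C4–C5 by a B-alkyl Suzuki coupling of ring A allylic acetate 20 with Z-vinyl iodide 33; retention at the vinyl iodide gives the Z C5=C6 olefin.
- Ring A is formed first: an enantioselective Diels–Alder reaction sets C1, C10 and C11, a Rubottom oxidation sets the C12 oxygen, enol triflate reduction gives C13=C14, and a CBS reduction sets C2.
- The oxolane is formed second: an Evans aldol on (S)-glyceraldehyde acetonide gives C7 and C17, followed by lactonisation and conversion to the methyl furanoside. The ten-membered ring is third, and the lactone carbonyl is made by oxidation at the end.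

Key step: step 27

Assumption: briarane numbering is used for every intermediate, and methyl furanosides are drawn as the anomer with OMe trans to the C17 methyl; the other anomer serves equally because C19 ends as the lactone carbonyl.

**Route**

Step 1
Reactants: 1 2,2-dimethoxyacetaldehyde; 2 ethyl 2-(triphenylphosphoranylidene)propanoate
Product: 3 ethyl (E)-4,4-dimethoxy-2-methylbut-2-enoate
Conditions: CH2Cl2, rt (1 as its 60 % aqueous solution)
Reagents that add atoms: none
Why: Wittig olefination with a stabilised α-methyl ylide gives the E enoate (ester trans to the acetal carbon), the geometry that later places the C1 methyl cis to C9.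

Step 2
Reactants: 3 ethyl (E)-4,4-dimethoxy-2-methylbut-2-enoate
Product: 4 ethyl (E)-2-methyl-4-oxobut-2-enoate
Conditions: 1 M aq. HCl, acetone, rt
Reagents that add atoms: water, O
Why: Acid-catalysed acetal hydrolysis frees the conjugated aldehyde without touching the ester, and the E isomer is the stable one.

Step 3
Reactants: 5 (E)-pent-3-en-2-one
Product: 6 (E)-2-(triisopropylsilyloxy)penta-1,3-diene
Conditions: i-Pr3SiOTf, Et3N, Et2O, 0 °C
Reagents that add atoms: triisopropylsilyl triflate, CC(C)[Si](C(C)C)(C(C)C)OS(=O)(=O)C(F)(F)F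
Why: Soft enolisation and O-silylation at the methyl group gives the cross-conjugated 2-silyloxy diene with the E olefin intact.

Step 4
Reactants: 4 ethyl (E)-2-methyl-4-oxobut-2-enoate; 6 (E)-2-(triisopropylsilyloxy)penta-1,3-diene
Product: 7 ethyl (1S,5S,6S)-6-formyl-1,5-dimethyl-3-(triisopropylsilyloxy)cyclohex-3-ene-1-carboxylate (ring A with C1 methyl, C10 formyl and C11 methyl all cis)
Conditions: o-tolyl-CBS-oxazaborolidine (20 mol %, in the enantiomer that leads to the 1S,5S,6S adduct), Tf2NH (18 mol %), CH2Cl2, −78 → −40 °C; Et3N quench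
Reagents that add atoms: none
Why: In this Lewis acid-catalysed Diels–Alder reaction the CH2 terminus of the diene (C14) bonds to C1 (β to the activated formyl group, para to the silyloxy carbon) and the methyl-bearing terminus (C11) to C10, the E dienophile fixes the C1 methyl cis to the C10 formyl, the formyl-endo transition state puts the outside C11 methyl cis to the formyl group, and the cationic oxazaborolidine, bound to the formyl oxygen with the α-C–H···O contact of enals lacking an α-substituent, shields one face so that the (1S,5S,6S) adduct is expected from the catalyst of the appropriate handedness.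

Step 5
Reactants: 7 ring A aldehyde ester
Product: 8 ring A C9 alcohol (6-hydroxymethyl analogue of 7)
Conditions: NaBH4, EtOH, −40 → 0 °C
Reagents that add atoms: none
Why: Chemoselective borohydride reduction of the aldehyde beside the hindered ester and the silyl enol ether removes the epimerisable C10 formyl group, and the trans-diaxial CH2OH and CO2Et groups of the preferred half-chair are slow to lactonise.

Step 6
Reactants: 8 ring A C9 alcohol
Product: 9 C9 tert-butyldimethylsilyl ether of 8
Conditions: TBSCl, imidazole, DMF, 0 °C → rt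
Reagents that add atoms: tert-butyldimethylsilyl chloride, CC(C)(C)[Si](C)(C)Cl
Why: Standard silylation of the primary alcohol blocks lactonisation and keeps C9 distinct from C2.

Step 7
Reactants: 9 C9 silyl ether
Product: 11 ring A C13 ketone with C12 OTIPS trans to the C11 methyl, via silyloxy epoxide 10 (not isolated)
Conditions: m-CPBA, NaHCO3, CH2Cl2, −20 → 20 °C
Reagents that add atoms: 3-chloroperbenzoic acid, OOC(=O)c1cccc(Cl)c1
Why: In this Rubottom oxidation the peracid oxygen adds to C12 of the enol ether on the face opposite the axial C10 CH2OTBS group and the C11 methyl, and opening of the silyloxy epoxide with 1,4-silyl migration gives the α-silyloxy ketone with the C12 oxygen on the face of the C1 ester.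

Step 8
Reactants: 11 ring A α-silyloxy ketone
Product: 13 C13 enol triflate with the C13=C14 double bond, via potassium enolate 12 (not isolated)
Conditions: KN(SiMe3)2, THF, −78 °C; PhNTf2, −78 → 0 °C
Reagents that add atoms: N-phenylbis(trifluoromethanesulfonimide), O=S(=O)(N(c1ccccc1)S(=O)(=O)C(F)(F)F)C(F)(F)F
Why: Kinetic deprotonation of an α-silyloxy ketone occurs at the unoxygenated CH2 (C14), C1 being quaternary, so O-triflation of the enolate fixes the olefin at C13=C14 and leaves C12 untouched.

Step 9
Reactants: 13 C13 enol triflate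
Product: 14 ethyl ring A ester with C13=C14, C12 OTIPS and C9 OTBS
Conditions: Pd(OAc)2 (5 mol %), PPh3, HCO2H, n-Bu3N, DMF, 60 °C
Reagents that add atoms: none
Why: Palladium-catalysed formate reduction of the enol triflate (oxidative addition to zerovalent palladium, formate exchange, decarboxylation, reductive elimination) replaces OTf by H with the olefin in place.

Step 10
Reactants: 14 ring A ester
Product: 15 ring A C2 primary alcohol
Conditions: i-Bu2AlH, CH2Cl2, −78 → 0 °C
Reagents that add atoms: none
Why: Hydride reduction of the neopentyl ester gives the primary alcohol, and the silyl ethers and the olefin are inert.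

Step 11
Reactants: 15 ring A C2 primary alcohol
Product: 16 ring A C2 aldehyde
Conditions: Dess–Martin periodinane, NaHCO3, CH2Cl2, rt
Reagents that add atoms: none
Why: Dess–Martin oxidation gives the non-enolisable aldehyde on the quaternary carbon under neutral conditions.

Step 12
Reactants: 16 ring A C2 aldehyde
Product: 17 C2 vinyl carbinols (both C2 epimers)
Conditions: CH2=CHMgBr, THF, −78 → −20 °C
Reagents that add atoms: vinylmagnesium bromide, C=C[Mg]Br
Why: Grignard 1,2-addition to the hindered aldehyde installs C3 and C4, and the C2 configuration is not relied on because it is erased in the next step.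

Step 13
Reactants: 17 C2 vinyl carbinols
Product: 18 C2 vinyl ketone
Conditions: Dess–Martin periodinane, NaHCO3, CH2Cl2, 0 °C → rt
Reagents that add atoms: none
Why: Dess–Martin oxidation of the allylic alcohols converges both epimers on one enone.

Step 14
Reactants: 18 C2 vinyl ketone
Product: 19 (2R)-allylic alcohol
Conditions: (S)-2-methyl-CBS-oxazaborolidine, catecholborane, toluene, −78 °C
Reagents that add atoms: none
Why: In this Corey–Bakshi–Shibata reduction the quaternary C1 is the large group and the vinyl group the small one, so the (S)-catalyst delivers hydride to the face that gives the (2R) carbinol by reagent control, with 1,2-selectivity at low temperature.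

Step 15
Reactants: 19 (2R)-allylic alcohol
Product: 20 (2R)-allylic acetate (ring A fragment)
Conditions: Ac2O, DMAP, pyridine, CH2Cl2, rt
Reagents that add atoms: acetic anhydride, CC(=O)OC(C)=O
Why: DMAP-catalysed acylation installs the C2 acetate of the target before the chain is extended.

Step 16
Reactants: 21 (R)-4-benzyl-3-propanoyloxazolidin-2-one; 22 (S)-2,2-dimethyl-1,3-dioxolane-4-carbaldehyde
Product: 24 (4R)-4-benzyl-3-[(2R,3R)-3-[(4S)-2,2-dimethyl-1,3-dioxolan-4-yl]-3-hydroxy-2-methylpropanoyl]oxazolidin-2-one, via boron enolate 23 (not isolated)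
Conditions: n-Bu2BOTf, i-Pr2NEt, CH2Cl2, 0 °C; 22, −78 → 0 °C; H2O2, pH 7 buffer, MeOH
Reagents that add atoms: none
Why: In this Evans syn-aldol reaction the Z boron enolate reacts through a Zimmerman–Traxler chair in which the (R)-auxiliary sets C17 as R and C8 syn to it, while C7 comes unchanged from the chiral pool aldehyde.

Step 17
Reactants: 24 Evans aldol adduct
Product: 26 (3R,4R,5S)-4-hydroxy-5-(hydroxymethyl)-3-methyloxolan-2-one, via triol imide 25 (not isolated)
Conditions: 1 M aq. HCl, THF, 45 °C
Reagents that add atoms: none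
Why: Acetonide hydrolysis frees the C7 and C6 hydroxyls and the γ-hydroxyl at C7 acylates intramolecularly (5-exo-trig lactonisation) with loss of the oxazolidinone, closing the five-membered ring with the C6 carbon and the C17 methyl cis.

Step 18
Reactants: 26 lactone diol
Product: 27 bis(tert-butyldimethylsilyl) ether of 26
Conditions: TBSCl (2.5 equiv), imidazole, DMF, rt
Reagents that add atoms: tert-butyldimethylsilyl chloride, CC(C)(C)[Si](C)(C)Cl
Why: Silylation of both hydroxyls protects C8–OH for the later oxidation and Wittig steps and ties up O6 so that only a furanose can form.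

Step 19
Reactants: 27 bis-silyl lactone
Product: 28 lactol (anomeric mixture)
Conditions: i-Bu2AlH (1.1 equiv), CH2Cl2, −78 °C
Reagents that add atoms: none
Why: Partial reduction of the γ-lactone stops at the lactol because the tetrahedral aluminium alkoxide is stable at −78 °C.

Step 20
Reactants: 28 lactol
Product: 29 methyl furanoside with C19 OMe, C8 OTBS and C6 OTBS
Conditions: PPTS (cat.), MeOH, 0 °C → rt
Reagents that add atoms: methanol, CO
Why: Acetal formation through the cyclic oxocarbenium ion gives the lactol methyl ether, expected mainly with OMe trans to the C17 methyl, and the silylated O6 rules out ring expansion.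

Step 21
Reactants: 29 bis-silyl methyl furanoside
Product: 30 C6 primary alcohol of the methyl furanoside
Conditions: HF·pyridine, pyridine, THF, 0 °C
Reagents that add atoms: none
Why: Buffered fluoride cleaves the primary silyl ether much faster than the secondary one at C8, and no alcohol solvent is present to open the acetal.

Step 22
Reactants: 30 C6 primary alcohol
Product: 31 C6 aldehyde of the methyl furanoside
Conditions: Dess–Martin periodinane, NaHCO3, CH2Cl2, 0 °C → rt
Reagents that add atoms: none
Why: Neutral Dess–Martin oxidation gives the α-alkoxy aldehyde without epimerising C7.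

Step 23
Reactants: 31 C6 aldehyde; 32 ethyltriphenylphosphonium iodide
Product: 33 (Z)-vinyl iodide methyl furanoside (oxolane fragment, iodine on C5 cis to C7)
Conditions: 32, n-BuLi, THF, 0 °C; I2, −78 °C; NaN(SiMe3)2, −20 °C; then 31, −78 → −20 °C
Reagents that add atoms: iodine, II
Why: Wittig olefination with the α-iodoethylidene ylide (Stork–Zhao type) gives the Z trisubstituted vinyl iodide under kinetic control, with iodine cis to C7.

Step 24
Reactants: 20 ring A allylic acetate; 33 (Z)-vinyl iodide
Product: 35 coupled seco compound with C9 OTBS, C8 OTBS, C12 OTIPS and C2 OAc, via alkylborane 34 (not isolated)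
Conditions: 9-BBN, THF, rt; then 33, PdCl2(dppf) (5 mol %), AsPh3, Cs2CO3, DMF/H2O, rt
Reagents that add atoms: none
Why: 9-BBN hydroborates only the monosubstituted olefin (boron on C4, the hindered ring olefin is left), and the B-alkyl Suzuki–Miyaura coupling forms C4–C5 with retention at the vinyl iodide, which gives the Z C5=C6 olefin.

Step 25
Reactants: 35 coupled seco compound
Product: 36 C8,C9-diol
Conditions: HF·pyridine, pyridine, THF, 0 °C → rt
Reagents that add atoms: none
Why: Buffered HF·pyridine removes the primary C9 and the secondary C8 TBS ethers, while the bulkier TIPS ether, the acetate and the methyl acetal survive.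

Step 26
Reactants: 36 C8,C9-diol
Product: 37 keto-aldehyde (C9 aldehyde on ring A, C8 ketone in the 5-methoxy-4-methyloxolan-3-one)
Conditions: Dess–Martin periodinane (3 equiv), NaHCO3, CH2Cl2, 0 °C → rt; used at once
Reagents that add atoms: none
Why: One buffered Dess–Martin oxidation converts both alcohols, so the β-methoxy ketone (prone to lose methanol and to epimerise at C7, C17 and C10 under acid or base) is exposed only to neutral conditions.

Step 27
Reactants: 37 keto-aldehyde
Product: 38 bicyclic cis-8,9-diol with the lactone masked as its lactol methyl ether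
Conditions: SmI2 (3 equiv, 0.1 M in THF), THF, −78 → 0 °C, 37 added by syringe pump to 1 mM
Reagents that add atoms: none
Why: SmI2 (divalent samarium) reduces the C9 aldehyde, the more easily reduced carbonyl, to a ketyl that adds to the C8 ketone held on the same trivalent samarium centre, and a second electron transfer gives the samarium 8,9-diolate; the closest known reaction type is the SmI2- or low-valent-titanium-mediated intramolecular pinacol coupling of keto-aldehydes to medium-ring and macrocyclic cis-diols. The ten-membered ring closes by C8–C9 bond formation in a 10-exo addition of the C9 ketyl radical to the C8 carbonyl carbon, helped by the Z C5=C6 olefin and the 1,2-attachment to ring A, and high dilution suppresses dimerisation. C8 is controlled by the oxolanone, in which the C6 chain on C7 and the methyl on C17 stand on the same face, so C9 enters anti to both and the five/ten ring junction becomes trans. C9 is controlled by the samarium bridge, which holds both oxygens syn in the bond-forming transition state and gives the cis-8,9-diol. The step needs C–C coupling to outrun reductive cleavage of the C7–O bond and loss of methanol from the β-methoxy ketone: the aldehyde is reduced first, the ring C7–O bond lies near the nodal plane of the carbonyl π system in the five-membered ring so its scission is slow, and the absence of HMPA, base and acid at low temperature spares the acetal and the C2 acetate.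

Step 28
Reactants: 38 cis-8,9-diol
Product: 39 C9 acetate of 38
Conditions: Ac2O, DMAP, pyridine, CH2Cl2, rt
Reagents that add atoms: acetic anhydride, CC(=O)OC(C)=O
Why: DMAP-catalysed acylation takes the secondary C9 hydroxyl and leaves the tertiary C8 hydroxyl free.

Step 29
Reactants: 39 C9 acetate
Product: 41 12-O-triisopropylsilyl ether of the target, via lactol 40 (not isolated)
Conditions: CrO3, H2SO4, acetone/H2O, 0 °C
Reagents that add atoms: water, O
Why: Under Jones oxidation conditions the methyl acetal is hydrolysed to the lactol, which hexavalent chromium oxidises to the γ-lactone, while the tertiary alcohol, the acetates and the TIPS ether should hold at 0 °C.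

Step 30
Reactants: 41 12-O-triisopropylsilyl ether of the target
Product: 42 CNP0222085.1 (target)
Conditions: HF·pyridine, THF, rt
Reagents that add atoms: none
Why: Fluoride cleavage of the Si–O bond frees the C12 hydroxyl without touching the lactone, the acetates or the tertiary alcohol.

**Compound list**

1 | 2,2-dimethoxyacetaldehyde | COC(OC)C=O | starting material
2 | ethyl 2-(triphenylphosphoranylidene)propanoate | CCOC(=O)C(C)=P(c1ccccc1)(c1ccccc1)c1ccccc1 | starting material
3 | ethyl (E)-4,4-dimethoxy-2-methylbut-2-enoate | CCOC(=O)/C(C)=C/C(OC)OC | intermediate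
4 | ethyl (E)-2-methyl-4-oxobut-2-enoate | CCOC(=O)/C(C)=C/C=O | intermediate
5 | (E)-pent-3-en-2-one | C/C=C/C(C)=O | starting material
6 | (E)-2-(triisopropylsilyloxy)penta-1,3-diene | C/C=C/C(=C)O[Si](C(C)C)(C(C)C)C(C)C | intermediate
7 | ethyl (1S,5S,6S)-6-formyl-1,5-dimethyl-3-(triisopropylsilyloxy)cyclohex-3-ene-1-carboxylate | O=C[C@H]1[C@@H](C)C=C(O[Si](C(C)C)(C(C)C)C(C)C)C[C@]1(C)C(=O)OCC | intermediate
8 | 6-(hydroxymethyl) analogue of 7 (C9 alcohol) | OC[C@H]1[C@@H](C)C=C(O[Si](C(C)C)(C(C)C)C(C)C)C[C@]1(C)C(=O)OCC | intermediate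
9 | C9 tert-butyldimethylsilyl ether of 8 | CC(C)(C)[Si](C)(C)OC[C@H]1[C@@H](C)C=C(O[Si](C(C)C)(C(C)C)C(C)C)C[C@]1(C)C(=O)OCC | intermediate
10 | C12,C13-epoxide of 9, oxygen on the face of the ester group | CC(C)(C)[Si](C)(C)OC[C@H]1[C@@H](C)[C@@H]2O[C@]2(O[Si](C(C)C)(C(C)C)C(C)C)C[C@]1(C)C(=O)OCC | intermediate
11 | ring A C13 ketone, C12 OTIPS trans to the C11 methyl, C9 OTBS, ethyl ester on C1 | CC(C)(C)[Si](C)(C)OC[C@H]1[C@@H](C)[C@H](O[Si](C(C)C)(C(C)C)C(C)C)C(=O)C[C@]1(C)C(=O)OCC | intermediate
12 | potassium C13(O)=C14 enolate of 11 | CC(C)(C)[Si](C)(C)OC[C@H]1[C@@H](C)[C@H](O[Si](C(C)C)(C(C)C)C(C)C)C(O[K])=C[C@]1(C)C(=O)OCC | intermediate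
13 | C13 enol triflate (C13=C14) | CC(C)(C)[Si](C)(C)OC[C@H]1[C@@H](C)[C@H](O[Si](C(C)C)(C(C)C)C(C)C)C(OS(=O)(=O)C(F)(F)F)=C[C@]1(C)C(=O)OCC | intermediate
14 | ethyl ring A ester with C13=C14, C12 OTIPS, C9 OTBS | CC(C)(C)[Si](C)(C)OC[C@H]1[C@@H](C)[C@H](O[Si](C(C)C)(C(C)C)C(C)C)C=C[C@]1(C)C(=O)OCC | intermediate
15 | ring A C2 primary alcohol | CC(C)(C)[Si](C)(C)OC[C@H]1[C@@H](C)[C@H](O[Si](C(C)C)(C(C)C)C(C)C)C=C[C@]1(C)CO | intermediate
16 | ring A C2 aldehyde | CC(C)(C)[Si](C)(C)OC[C@H]1[C@@H](C)[C@H](O[Si](C(C)C)(C(C)C)C(C)C)C=C[C@]1(C)C=O | intermediate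
17 | C2 vinyl carbinols (both C2 epimers) | CC(C)(C)[Si](C)(C)OC[C@H]1[C@@H](C)[C@H](O[Si](C(C)C)(C(C)C)C(C)C)C=C[C@]1(C)C(O)C=C | intermediate
18 | C2 vinyl ketone | CC(C)(C)[Si](C)(C)OC[C@H]1[C@@H](C)[C@H](O[Si](C(C)C)(C(C)C)C(C)C)C=C[C@]1(C)C(=O)C=C | intermediate
19 | (2R)-allylic alcohol | CC(C)(C)[Si](C)(C)OC[C@H]1[C@@H](C)[C@H](O[Si](C(C)C)(C(C)C)C(C)C)C=C[C@]1(C)[C@H](O)C=C | intermediate
20 | (2R)-allylic acetate (ring A fragment) | CC(C)(C)[Si](C)(C)OC[C@H]1[C@@H](C)[C@H](O[Si](C(C)C)(C(C)C)C(C)C)C=C[C@]1(C)[C@H](OC(C)=O)C=C | intermediate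
21 | (R)-4-benzyl-3-propanoyloxazolidin-2-one | CCC(=O)N1[C@H](Cc2ccccc2)COC1=O | starting material
22 | (S)-2,2-dimethyl-1,3-dioxolane-4-carbaldehyde | O=C[C@@H]1COC(C)(C)O1 | starting material
23 | dibutylboron Z-enolate of 21 | C/C=C(\OB(CCCC)CCCC)N1[C@H](Cc2ccccc2)COC1=O | intermediate
24 | (4R)-4-benzyl-3-[(2R,3R)-3-[(4S)-2,2-dimethyl-1,3-dioxolan-4-yl]-3-hydroxy-2-methylpropanoyl]oxazolidin-2-one | O=C(N1[C@H](Cc2ccccc2)COC1=O)[C@H](C)[C@@H](O)[C@@H]1COC(C)(C)O1 | intermediate
25 | triol imide from 24 (acetonide removed) | O=C(N1[C@H](Cc2ccccc2)COC1=O)[C@H](C)[C@@H](O)[C@@H](O)CO | intermediate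
26 | (3R,4R,5S)-4-hydroxy-5-(hydroxymethyl)-3-methyloxolan-2-one | O=C1O[C@@H](CO)[C@H](O)[C@H]1C | intermediate
27 | bis(tert-butyldimethylsilyl) ether of 26 | O=C1O[C@@H](CO[Si](C)(C)C(C)(C)C)[C@H](O[Si](C)(C)C(C)(C)C)[C@H]1C | intermediate
28 | lactol from 27 (anomeric mixture) | OC1O[C@@H](CO[Si](C)(C)C(C)(C)C)[C@H](O[Si](C)(C)C(C)(C)C)[C@H]1C | intermediate
29 | methyl furanoside with C8 OTBS and C6 OTBS | CO[C@@H]1O[C@@H](CO[Si](C)(C)C(C)(C)C)[C@H](O[Si](C)(C)C(C)(C)C)[C@H]1C | intermediate
30 | C6 primary alcohol of the methyl furanoside | CO[C@@H]1O[C@@H](CO)[C@H](O[Si](C)(C)C(C)(C)C)[C@H]1C | intermediate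
31 | C6 aldehyde of the methyl furanoside | CO[C@@H]1O[C@@H](C=O)[C@H](O[Si](C)(C)C(C)(C)C)[C@H]1C | intermediate
32 | ethyltriphenylphosphonium iodide | CC[P+](c1ccccc1)(c1ccccc1)c1ccccc1.[I-] | starting material
33 | (Z)-vinyl iodide methyl furanoside (oxolane fragment) | CO[C@@H]1O[C@@H](/C=C(/C)I)[C@H](O[Si](C)(C)C(C)(C)C)[C@H]1C | intermediate
34 | B-alkyl-9-borabicyclo[3.3.1]nonane from 20 (boron on C4) | CC(C)(C)[Si](C)(C)OC[C@H]1[C@@H](C)[C@H](O[Si](C(C)C)(C(C)C)C(C)C)C=C[C@]1(C)[C@H](OC(C)=O)CCB1C2CCCC1CCC2 | intermediate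
35 | coupled seco compound (C9 OTBS, C8 OTBS, C12 OTIPS, C2 OAc, Z C5=C6) | CC(C)(C)[Si](C)(C)OC[C@H]1[C@@H](C)[C@H](O[Si](C(C)C)(C(C)C)C(C)C)C=C[C@]1(C)[C@H](OC(C)=O)CC/C(C)=C\[C@@H]1O[C@@H](OC)[C@H](C)[C@H]1O[Si](C)(C)C(C)(C)C | intermediate
36 | C8,C9-diol | OC[C@H]1[C@@H](C)[C@H](O[Si](C(C)C)(C(C)C)C(C)C)C=C[C@]1(C)[C@H](OC(C)=O)CC/C(C)=C\[C@@H]1O[C@@H](OC)[C@H](C)[C@H]1O | intermediate
37 | keto-aldehyde (C9 aldehyde, C8 ketone) | O=C[C@H]1[C@@H](C)[C@H](O[Si](C(C)C)(C(C)C)C(C)C)C=C[C@]1(C)[C@H](OC(C)=O)CC/C(C)=C\[C@@H]1O[C@@H](OC)[C@H](C)C1=O | intermediate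
38 | bicyclic cis-8,9-diol lactol methyl ether | O[C@@H]1[C@H]2[C@@H](C)[C@H](O[Si](C(C)C)(C(C)C)C(C)C)C=C[C@]2(C)[C@H](OC(C)=O)CC/C(C)=C\[C@@H]2O[C@@H](OC)[C@H](C)[C@]21O | intermediate
39 | C9 acetate of 38 | CC(=O)O[C@@H]1[C@H]2[C@@H](C)[C@H](O[Si](C(C)C)(C(C)C)C(C)C)C=C[C@]2(C)[C@H](OC(C)=O)CC/C(C)=C\[C@@H]2O[C@@H](OC)[C@H](C)[C@]21O | intermediate
40 | lactol from 39 (C19 OH, anomeric mixture) | CC(=O)O[C@@H]1[C@H]2[C@@H](C)[C@H](O[Si](C(C)C)(C(C)C)C(C)C)C=C[C@]2(C)[C@H](OC(C)=O)CC/C(C)=C\[C@@H]2OC(O)[C@H](C)[C@]21O | intermediate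
41 | 12-O-triisopropylsilyl ether of the target | CC(=O)O[C@@H]1[C@H]2[C@@H](C)[C@H](O[Si](C(C)C)(C(C)C)C(C)C)C=C[C@]2(C)[C@H](OC(C)=O)CC/C(C)=C\[C@@H]2OC(=O)[C@H](C)[C@]21O | intermediate
42 | CNP0222085.1 | CC(=O)O[C@@H]1[C@H]2[C@@H](C)[C@H](O)C=C[C@]2(C)[C@H](OC(C)=O)CC/C(C)=C\[C@@H]2OC(=O)[C@H](C)[C@]21O | target

**Step count**

Total: 30 steps. Longest linear sequence: 21 steps (steps 1, 2, 4–15 and 24–30).

**Steps most likely to fail**

1. Step 27. Ten-membered ring closure of the C9 ketyl may be slower than reductive scission of the C7–O bond next to the ketone, loss of methanol from the β-methoxy ketone, or plain reduction of both carbonyls.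
 Fallback: the C8–C9 closure is kept but changed to a samarium ketyl–olefin addition onto a tetronate, which has no ketone at C8 and carries C19 already as the lactone.
 - From 33, n-Bu4NF removes the C8 silyl group to give the furanoside alcohol F1.
 - CrO3/H2SO4 oxidises both the C8 alcohol and the acetal to the tetronic acid F2.
 - Mitsunobu etherification with 4-methoxybenzyl alcohol (PPh3, DIAD) gives the 4-O-PMB tetronate F3.
 - Suzuki coupling of F3 with alkylborane 34 under the conditions of step 24 gives the seco tetronate F4.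
 - HF·pyridine gives the C9 alcohol F5, and Dess–Martin periodinane gives the aldehyde F6.
 - SmI2 with MeOH in THF at high dilution adds the C9 ketyl to C8, the alkoxy-bearing β-carbon of the butenolide (the reaction type known for aldehyde/β-alkoxyacrylate cyclisations), anti to C6; the samarium enolate is protonated at C17 to give the bicyclic lactone F7.
 - Acetylation gives F8, and DDQ removes the PMB ether to give 41, which rejoins the route before step 30.

2. Step 4. The β,β-disubstituted enal may react with poor facial discrimination or with regiochemical leakage under the chiral catalyst.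
 Fallback: 4 and 6 are combined with Me2AlCl (CH2Cl2, −78 °C) to give racemic adduct F9, and NaBH4 gives racemic alcohol F10. Esterification with (S)-O-methylmandelic acid (DCC, DMAP) gives the diastereomeric esters F11 (from 8) and F12 (from the enantiomer of 8), which are separated by chromatography. K2CO3/MeOH on F11 returns 8, which rejoins the route at step 6.

3. Step 29. The strongly acidic oxidant may strip the C12 silyl ether and oxidise the freed allylic alcohol, or ionise the allylic C7–O bond.
 Fallback: the oxidation is split into two non-forcing operations. 39 is hydrolysed with AcOH/THF/H2O and lactol 40 is isolated, then oxidised with PhI(OAc)2 and catalytic TEMPO (or Ag2CO3 on Celite) to 41, which rejoins the route at step 30.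

Further compounds
F1 | step 27 | methyl furanoside C8 alcohol with the (Z)-vinyl iodide | CO[C@@H]1O[C@@H](/C=C(/C)I)[C@H](O)[C@H]1C
F2 | step 27 | (5S)-4-hydroxy-5-[(Z)-2-iodoprop-1-enyl]-3-methylfuran-2(5H)-one (tetronic acid) | CC1=C(O)[C@H](/C=C(/C)I)OC1=O
F3 | step 27 | 4-O-(4-methoxybenzyl) tetronate vinyl iodide | CC1=C(OCc2ccc(OC)cc2)[C@H](/C=C(/C)I)OC1=O
F4 | step 27 | seco tetronate (C9 OTBS, C12 OTIPS, C2 OAc) | CC(C)(C)[Si](C)(C)OC[C@H]1[C@@H](C)[C@H](O[Si](C(C)C)(C(C)C)C(C)C)C=C[C@]1(C)[C@H](OC(C)=O)CC/C(C)=C\[C@@H]1OC(=O)C(C)=C1OCc1ccc(OC)cc1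
F5 | step 27 | seco tetronate C9 alcohol | OC[C@H]1[C@@H](C)[C@H](O[Si](C(C)C)(C(C)C)C(C)C)C=C[C@]1(C)[C@H](OC(C)=O)CC/C(C)=C\[C@@H]1OC(=O)C(C)=C1OCc1ccc(OC)cc1
F6 | step 27 | seco tetronate C9 aldehyde | O=C[C@H]1[C@@H](C)[C@H](O[Si](C(C)C)(C(C)C)C(C)C)C=C[C@]1(C)[C@H](OC(C)=O)CC/C(C)=C\[C@@H]1OC(=O)C(C)=C1OCc1ccc(OC)cc1
F7 | step 27 | bicyclic lactone with C9 OH and C8 O-PMB | O[C@@H]1[C@H]2[C@@H](C)[C@H](O[Si](C(C)C)(C(C)C)C(C)C)C=C[C@]2(C)[C@H](OC(C)=O)CC/C(C)=C\[C@@H]2OC(=O)[C@H](C)[C@]21OCc1ccc(OC)cc1
F8 | step 27 | C9 acetate of F7 | CC(=O)O[C@@H]1[C@H]2[C@@H](C)[C@H](O[Si](C(C)C)(C(C)C)C(C)C)C=C[C@]2(C)[C@H](OC(C)=O)CC/C(C)=C\[C@@H]2OC(=O)[C@H](C)[C@]21OCc1ccc(OC)cc1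
F9 | step 4 | racemic 7 | O=C[C@H]1[C@@H](C)C=C(O[Si](C(C)C)(C(C)C)C(C)C)C[C@]1(C)C(=O)OCC.O=C[C@@H]1[C@H](C)C=C(O[Si](C(C)C)(C(C)C)C(C)C)C[C@@]1(C)C(=O)OCC
F10 | step 4 | racemic 8 | OC[C@H]1[C@@H](C)C=C(O[Si](C(C)C)(C(C)C)C(C)C)C[C@]1(C)C(=O)OCC.OC[C@@H]1[C@H](C)C=C(O[Si](C(C)C)(C(C)C)C(C)C)C[C@@]1(C)C(=O)OCC
F11 | step 4 | (S)-O-methylmandelate of 8 | CO[C@@H](c1ccccc1)C(=O)OC[C@H]1[C@@H](C)C=C(O[Si](C(C)C)(C(C)C)C(C)C)C[C@]1(C)C(=O)OCC
F12 | step 4 | (S)-O-methylmandelate of the enantiomer of 8 | CO[C@@H](c1ccccc1)C(=O)OC[C@@H]1[C@H](C)C=C(O[Si](C(C)C)(C(C)C)C(C)C)C[C@@]1(C)C(=O)OCC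
F0 | step 29 | none | none
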